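The numbers of this flask are made up; no experiment stands behind them.

The target in this flask forms from substrate and a reagent that crosses over from the second phase, and it decomposes in solution while its crystals stand by.

    target ⇌ product in the second phase, rate k1*([target] - [product in the second phase]/K1) per volume of the first phase (K1 = 1.7, k1 = 0.00171 /s)
    substrate + target → side product (k2 = 1.07 × 10⁻⁴ /M/s)
    crystals ⇌ target, rate k3*(cs3 - [target]) while solid is left; crystals form when [target] > cs3 (cs3 = 8.3 mM, k3 = 0.00524 /s)
    substrate + reagent in the reaction phase → target (k4 = 0.0166 /M/s)
    target → decomposed product (k5 = 1.03 × 10⁻⁴ /s)
    reagent in the reaction phase ⇌ reagent in the second phase, rate k6*([reagent in the reaction phase] - [reagent in the second phase]/K6) per volume of the first phase (K6 = 0.509, k6 = 1.14 × 10⁻⁴ /s)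
substrate 0.10 M; reagent in the second phase 0.800 equiv; time 20 h; volume of the second phase over the first 0.50
- a species is counted by the substrate in it: one side product counts as two
- amounts and yields of target count product in the second phase and crystals too
- in the second phase: reagent in the second phase, product in the second phase; everything else is in the first
- charges count per volume of the first phase; a concentration in a rate is the amount of a species over the volume of its own phase; every rate counts per litre of the first phase
- given per volume of solution although it is solid: crystals
- run time (flask): 20 h
1. target and product in the second phase and crystals together at 20 h, in percent of the substrate charged
2. concentration of target in solution at 20 h, in percent of saturation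

The reagent is the limiting reagent, so the ceiling on target in its forms is 80.0% of the charge. Dissolved target has a half-life of 1.9 h by decomposition, shorter than 18 h by side product with substrate as charged, so the reckoning here follows decomposition.

Two extreme versions of this flask can be solved by hand. In the first, target stands at the ceiling from the start, stays dissolved and decays first-order; that half-life is short against 20 h, and 0.0481% of the charge remains. In the second, solid stands throughout, and dissolution balances decomposition in the solution, which stands at 98.1% of saturation. Decomposition is then zero-order in total target: 0.0302 /h, the saturation drain, meaning the decomposition rate at that level over the substrate charged. Over 20 h it takes 60.4%, and side product, reckoned with substrate at 20.0% of its charge, costs about 1.28% of the charge in target, which leaves 18.4%.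

The two liquid phases hold 15.4% of the charge at saturation, less than the ceiling, so the real flask should follow the second version while solid lasts. That capacity is also less than the 18.4% left, so this reckoning keeps about 3.00% of the charge as solid at the asked time and puts the end of the solid near 21.0 h.

The forecast gives 17.5% and 100%, lower than this reckoning on yield and higher on saturation, holding that “a little solid should survive and the solution should still be essentially saturated”.

The simulation gives 17.3% and 98.0%, with crystals at 2.30% and decomposed product at 61.2% against the 60.4% of the drain, so the forecast stands within its tolerance; the yield of this flask moves 5 points with reagent in the second phase at 0.749 equiv or 0.849 equiv. The neighbouring flask, read at 5.0 h, takes the same reckoning: the ceiling less 15.1% of saturation drain and 0.320% of side-product cost leaves 64.6%. That flask holds crystals at 47.5% and decomposed product at 15.9%, and it gives 62.7%.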